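L is conserved here: what you charged is either still L or has become X, and since X is meant with its E, you read the X column as it stands and add nothing to it. So work with f, [L] over its charge, which is one minus X.

- eta: L 1.9 M; G 120 mM (held); Z 5.8 mM; run made earlier
- flask: L 2.9 M; G 120 mM (held); Z 5.8 mM; time 50 min

eta run (percent of the L charged)

| time / min | X / % | E / % |
|---|---|---|
| 8.00 | 7 | 3 |
| 15.0 | 8 | 9 |
| 25.0 | 16 | 10 |
| 30.0 | 17 | 14 |
| 40.0 | 23 | 23 |
| 50.0 | 30 | 23 |

(each reading ± 2 percentage points)

- X is meant together with its E
- at the start none of G is in solution

- midnight: doubling the saturation concentration of G, all else as stated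
- autumn: doubling the transfer coefficient of G, all else as stated
- spring: doubling the amount of Z, all else as stated

1. amount of X and E together at 50 min, in percent of the L charged
2. the change that raises the amount of X and E together at 50 min, in percent of the L charged most ("none" if none brings more than 2 percentage points) (midnight / autumn / spring / none)
3. amount of X and E together at 50 min, in percent of the L charged, after midnight

The eta run's last reading, X 30 % at 50.0 min, gives κ = ln(1/f)/t, 0.00713 min⁻¹: the decay constant, a pseudo-first-order constant, read with a scatter of 2 percentage points in X.

From above: if κ holds at the richer charge, f carries over and the flask reaches 30.0 %. From below: if the supply of G caps the molar rate, the flask makes the same 0.570 M as eta, which is 19.7 % of its charge. The eta readings, 16 % at 25.0 min and a further 14 points by 50.0 min, cannot part these limits at that scatter, so you commit to the midpoint, 24.8 %.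

Midnight acts in both limits: f squared gives 51.0 %, a doubled molar rate gives 39.3 %, and the midpoint is 45.2 %. Autumn and spring each act in one limit, so you pick midnight.

The forecast, calling the rate “effectively zero order in L”, says 36 %, midnight and 67 %, higher than both brackets.

The flask gives 24.0 %. The best change is midnight, which adds 19 points and reaches 43.4 %; spring adds 6.6 points and autumn 5.4 points.

    G ⇌ Q, rate k1*(csat - [Q]) (kL = 0.00940 s⁻¹)
    L + Q + Z → Z + X (k = 2.20 M⁻² s⁻¹)
    Q + X ⇌ E, settled at all times (K = 97.0 M⁻¹)
    2 Z ⇌ J, settled at all times (K = 3600 M⁻¹)
    Z ⇌ D (K = 5.00, k = 0.0180 s⁻¹)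

Eta's κ, 0.00713 min⁻¹, is a reading at eta's own charge; the same reckoning on the flask's result gives 0.00548 min⁻¹. Carried to the same flask read at 3.0 h, it leaves 37.3 % of the L and gives X 62.7 %. That flask gives 67.6 %, more than reckoned, with 32.4 % of the L left, so its κ is 0.00626 min⁻¹. Dissolved Q in this flask stood at 0.0768 M at 50.0 min and at 0.0962 M at 180 min.

(All runs are calculated on assumed constants.)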